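**Strategy.** Ring A (the tetrahydrofuran O1–C2–C3–C4–C5) is disconnected at C4–C5. Because C5 is a plain O–CH2 and C4 bears only the arylmethyl branch, this bond can be the double bond of a 2,3-dihydrofuran made by ring-closing metathesis. One operation closes ring A on the complete carbon skeleton and leaves an enol ether whose hydrogenation anti to the C3 silyloxymethyl group sets C4. The precursor is the O-vinyl ether of a syn-aldol-derived homoallylic alcohol (C2, C3 fixed by an oxazolidinone aldol) whose 1,1-disubstituted alkene carries the preformed trans-dihydrobenzofuranylmethyl unit; all hydroxyls are silylated so that no hydrogenolysis is needed at the end.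

Key step: step 21

Remarks on the chemistry (assumptions):
- Locants: ring A = O1, C2 (aryl), C3 (CH2O), C4 (arylmethyl), C5; primed locants = dihydrobenzofuran (O1', C2' aryl, C3' CH2O, C4' OMe, C6' CH2).
- Assuming the usual sense of the Evans syn-aldol, the (R)-oxazolidinone gives C2 (R)/C3 (S) of ring A and the (S)-oxazolidinone gives C3' (R); both enantiomers are therefore used.
- DBF* = (2S,3R)-3-[(tert-butyldimethylsilyloxy)methyl]-4-methoxy-2-[3-methoxy-4-(triisopropylsilyloxy)phenyl]-2,3-dihydro-1-benzofuran-6-yl.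
- Compounds 1, 4, 8, 11, 21, 23, 29 and 36 are taken as purchased.

**Fragment 1: dihydrobenzofuranylmethyl chloride (steps 1–12)**

Step 1
Reactants: 1 3-hydroxy-5-methoxybenzaldehyde
Product: 2 3-(1,3-dioxolan-2-yl)-5-methoxyphenol
Conditions: HOCH2CH2OH, p-TsOH·H2O (cat.), toluene, reflux, Dean–Stark
Reagents that add atoms: ethylene glycol, OCCO
Why: Acid-catalysed acetalisation with azeotropic removal of water masks the aldehyde as a dioxolane that tolerates butyllithium and later returns the formyl group as the handle for the benzylic carbon.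

Step 2
Reactants: 2 3-(1,3-dioxolan-2-yl)-5-methoxyphenol
Product: 3 2-[3-methoxy-5-(methoxymethoxy)phenyl]-1,3-dioxolane
Conditions: MeOCH2Cl, i-Pr2NEt, CH2Cl2, 0 °C → rt
Reagents that add atoms: chloromethyl methyl ether, COCCl
Why: O-Alkylation of the phenol (Williamson type) installs the methoxymethyl ether, which directs the coming lithiation and is an acid-labile mask for the future ring oxygen O1'.

Step 3
Reactants: 3 2-[3-methoxy-5-(methoxymethoxy)phenyl]-1,3-dioxolane; 4 ethylene oxide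
Product: 6 2-[4-(1,3-dioxolan-2-yl)-2-methoxy-6-(methoxymethoxy)phenyl]ethanol, via aryllithium 5 (not isolated)
Conditions: n-BuLi, THF, 0 °C; then 4, 0 °C → rt; H2O
Reagents that add atoms: none
Why: Directed ortho-metalation removes the proton flanked by the methoxymethoxy and methoxy groups (doubly acidified and chelated), and the aryllithium opens the epoxide by SN2 attack to give the 2-arylethanol.

Step 4
Reactants: 6 2-[4-(1,3-dioxolan-2-yl)-2-methoxy-6-(methoxymethoxy)phenyl]ethanol
Product: 7 [4-(1,3-dioxolan-2-yl)-2-methoxy-6-(methoxymethoxy)phenyl]acetic acid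
Conditions: TEMPO (cat.), NaOCl (cat.), NaClO2, MeCN, phosphate buffer pH 6.7, 35 °C
Reagents that add atoms: sodium chlorite, [Na+].[O-]Cl=O
Why: Oxoammonium-catalysed oxidation with chlorite as terminal oxidant takes the primary alcohol through the aldehyde to the acid near neutral pH, which spares both acetals and, with only catalytic hypochlorite, should avoid ring chlorination.

Step 5
Reactants: 7 [4-(1,3-dioxolan-2-yl)-2-methoxy-6-(methoxymethoxy)phenyl]acetic acid; 8 (S)-4-benzyl-2-oxazolidinone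
Product: 10 (S)-4-benzyl-3-{[4-(1,3-dioxolan-2-yl)-2-methoxy-6-(methoxymethoxy)phenyl]acetyl}oxazolidin-2-one, via mixed anhydride 9 (not isolated)
Conditions: t-BuCOCl, Et3N, THF, –20 °C; then LiCl, 8, –20 °C → rt
Reagents that add atoms: none
Why: N-Acylation of the oxazolidinone through the mixed pivalic anhydride, which is attacked at the less hindered arylacetyl carbonyl under LiCl/amine activation.

Step 6
Reactants: 11 vanillin
Product: 12 3-methoxy-4-(triisopropylsilyloxy)benzaldehyde
Conditions: i-Pr3SiCl, imidazole, DMF, rt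
Reagents that add atoms: chlorotriisopropylsilane, CC(C)[Si](Cl)(C(C)C)C(C)C
Why: Silylation of the phenol gives a bulky aryl silyl ether that should survive Lewis acid, hydride, aqueous acid and organozinc chemistry and is removed by fluoride at the end.

Step 7
Reactants: 10 (S)-4-benzyl-3-{[4-(1,3-dioxolan-2-yl)-2-methoxy-6-(methoxymethoxy)phenyl]acetyl}oxazolidin-2-one; 12 3-methoxy-4-(triisopropylsilyloxy)benzaldehyde
Product: 15 (S)-4-benzyl-3-{(2S,3S)-2-[4-(1,3-dioxolan-2-yl)-2-methoxy-6-(methoxymethoxy)phenyl]-3-hydroxy-3-[3-methoxy-4-(triisopropylsilyloxy)phenyl]propanoyl}oxazolidin-2-one, via boron enolate 13 (not isolated), via boron aldolate 14 (not isolated)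
Conditions: Bu2BOTf, i-Pr2NEt, CH2Cl2, –78 → 0 °C; 12, –78 → 0 °C; pH 7 buffer, MeOH, 30% H2O2, 0 °C
Reagents that add atoms: none
Why: Evans syn-aldol: the Z boron enolate reacts through a closed chair transition state on the face away from the auxiliary benzyl group, which sets the α-carbon (the later C3', R after reduction) and the syn carbinol (S); the carbinol is reset in step 9.

Step 8
Reactants: 15 the syn-aldol imide of step 7
Product: 16 (1S,2R)-2-[4-(1,3-dioxolan-2-yl)-2-methoxy-6-(methoxymethoxy)phenyl]-1-[3-methoxy-4-(triisopropylsilyloxy)phenyl]propane-1,3-diol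
Conditions: LiBH4, MeOH (1 equiv), THF, 0 °C
Reagents that add atoms: none
Why: Reductive cleavage of the imide by borohydride gives the primary alcohol and returns the auxiliary without touching the α-stereocentre.

Step 9
Reactants: 16 the 1,3-diol of step 8
Product: 17 (2S,3R)-3-(hydroxymethyl)-4-methoxy-2-[3-methoxy-4-(triisopropylsilyloxy)phenyl]-2,3-dihydro-1-benzofuran-6-carbaldehyde
Conditions: 3 M aq. HCl, THF, 45 °C
Reagents that add atoms: none
Why: Aqueous acid hydrolyses the dioxolane and the methoxymethyl ether, ionises the electron-rich benzylic alcohol and lets the freed phenol close the five-membered ring on the cation (SN1 cyclo-etherification); the aryl group settles trans to the C3' hydroxymethyl group, so C2' (S) is set by C3' under reversible conditions.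

Step 10
Reactants: 17 the dihydrobenzofuran aldehyde alcohol of step 9
Product: 18 (2S,3R)-3-[(tert-butyldimethylsilyloxy)methyl]-4-methoxy-2-[3-methoxy-4-(triisopropylsilyloxy)phenyl]-2,3-dihydro-1-benzofuran-6-carbaldehyde
Conditions: t-BuMe2SiCl, imidazole, DMF, rt
Reagents that add atoms: tert-butyldimethylsilyl chloride, CC(C)(C)[Si](C)(C)Cl
Why: Silylation of the only hydroxyl protects C3'–CH2OH while the aldehyde keeps the benzylic carbon distinguishable.

Step 11
Reactants: 18 the silylated aldehyde of step 10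
Product: 19 DBF*-methanol
Conditions: NaBH4, MeOH/THF, 0 °C
Reagents that add atoms: none
Why: Borohydride reduction of the aryl aldehyde gives the benzylic alcohol; the silyl ethers are inert.

Step 12
Reactants: 19 DBF*-methanol
Product: 20 DBF*-methyl chloride
Conditions: PPh3, N-chlorosuccinimide, CH2Cl2, 0 °C → rt
Reagents that add atoms: N-chlorosuccinimide, O=C1CCC(=O)N1Cl
Why: Appel-type chlorination through the alkoxyphosphonium salt converts the benzylic alcohol to the chloride under neutral conditions that spare the silyl ethers and the acid-sensitive C2'–O1' bond.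

**Fragment 2: bromoalkenyl imide (steps 13–14)**

Step 13
Reactants: 21 3-bromo-3-buten-1-ol
Product: 22 3-bromobut-3-enoic acid
Conditions: CrO3, H2SO4, H2O, acetone, 0 °C
Reagents that add atoms: water, O
Why: Jones oxidation takes the primary alcohol through the aldehyde hydrate to the acid; the vinyl bromide is inert and the acidic medium does not move the double bond into conjugation.

Step 14
Reactants: 22 3-bromobut-3-enoic acid; 23 (R)-4-benzyl-2-oxazolidinone
Product: 26 (R)-4-benzyl-3-(3-bromobut-3-enoyl)oxazolidin-2-one, via acid chloride 24 (not isolated), via lithiated oxazolidinone 25 (not isolated)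
Conditions: (COCl)2, DMF (cat.), CH2Cl2, 0 °C → rt, evaporate; separately 23, n-BuLi, THF, –78 °C; then 24, –78 → 0 °C
Reagents that add atoms: none
Why: Acid chloride formation and N-acylation of the lithiated oxazolidinone at low temperature, without amine base, should give the imide with the β,γ-double bond left out of conjugation.

**Union, ring A and endgame (steps 15–23; step 16 prepares fragment 3)**

Step 15
Reactants: 20 DBF*-methyl chloride; 26 (R)-4-benzyl-3-(3-bromobut-3-enoyl)oxazolidin-2-one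
Product: 28 (R)-4-benzyl-3-[3-(DBF*-methyl)but-3-enoyl]oxazolidin-2-one, via benzylzinc chloride 27 (not isolated)
Conditions: Zn dust, LiCl, THF, 25 °C; then 26, Pd(OAc)2 (2 mol %), SPhos (4 mol %), THF, 25 °C
Reagents that add atoms: none
Why: LiCl-promoted zinc insertion into the benzylic C–Cl bond, then Negishi coupling (oxidative addition of zerovalent palladium to the alkenyl bromide, transmetalation, reductive elimination) forms the CH2–C(=CH2) bond; imide and silyl ethers tolerate the organozinc.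

Step 16
Reactants: 29 isovanillin
Product: 30 4-methoxy-3-(triisopropylsilyloxy)benzaldehyde
Conditions: i-Pr3SiCl, imidazole, DMF, rt
Reagents that add atoms: chlorotriisopropylsilane, CC(C)[Si](Cl)(C(C)C)C(C)C
Why: Silylation of the phenol, as in step 6, gives the aldehyde for the ring-A aldol with a fluoride-labile protecting group.

Step 17
Reactants: 28 (R)-4-benzyl-3-[3-(DBF*-methyl)but-3-enoyl]oxazolidin-2-one; 30 4-methoxy-3-(triisopropylsilyloxy)benzaldehyde
Product: 33 (R)-4-benzyl-3-[(2R)-2-{(R)-hydroxy[4-methoxy-3-(triisopropylsilyloxy)phenyl]methyl}-3-(DBF*-methyl)but-3-enoyl]oxazolidin-2-one, via boron enolate 31 (not isolated), via boron aldolate 32 (not isolated)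
Conditions: Bu2BOTf, i-Pr2NEt, CH2Cl2, –78 → 0 °C; 30, –78 → 0 °C; pH 7 buffer, MeOH, 30% H2O2, 0 °C
Reagents that add atoms: none
Why: Evans syn-aldol: the Z boron dienolate reacts at its α-carbon through a closed chair transition state on the face away from the benzyl group of the (R)-auxiliary, setting the later C3 and C2 of ring A in the syn relationship that becomes 2,3-trans in the ring.

Step 18
Reactants: 33 the syn-aldol imide of step 17
Product: 34 (1R,2S)-1-[4-methoxy-3-(triisopropylsilyloxy)phenyl]-2-[3-(DBF*)prop-1-en-2-yl]propane-1,3-diol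
Conditions: LiBH4, MeOH (1 equiv), THF, 0 °C
Reagents that add atoms: none
Why: Reductive removal of the auxiliary by borohydride gives the 1,3-diol without epimerising the α-carbon or moving the alkene.

Step 19
Reactants: 34 the 1,3-diol of step 18
Product: 35 (1R,2S)-1-[4-methoxy-3-(triisopropylsilyloxy)phenyl]-3-methylidene-4-(DBF*)-2-[(triisopropylsilyloxy)methyl]butan-1-ol
Conditions: i-Pr3SiCl, imidazole, DMF, 0 °C → rt
Reagents that add atoms: chlorotriisopropylsilane, CC(C)[Si](Cl)(C(C)C)C(C)C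
Why: Silylation is selective for the primary hydroxyl over the hindered benzylic one; the bulky triisopropylsilyl group enlarges the C3 substituent that later shields one face of ring A.

Step 20
Reactants: 35 the mono-silylated alcohol of step 19; 36 vinyl acetate
Product: 37 vinyl ether of 35 (O-vinyl on the benzylic oxygen; C2 R, C3 S in ring-A locants)
Conditions: [Ir(cod)Cl]2 (2 mol %), Na2CO3, toluene, 100 °C
Reagents that add atoms: none
Why: Iridium-catalysed transvinylation: the iridium alkoxide adds across vinyl acetate and β-acetate elimination releases the vinyl ether, while Na2CO3 takes up the acetic acid so that the enol ether and the benzylic C–O bond survive.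

Step 21
Reactants: 37 vinyl ether of 35
Product: 38 (2R,3S)-2-[4-methoxy-3-(triisopropylsilyloxy)phenyl]-4-(DBF*-methyl)-3-[(triisopropylsilyloxy)methyl]-2,3-dihydrofuran
Conditions: RuCl2(=CHPh)(PCy3)(H2IMes), the second-generation Grubbs catalyst (10 mol % in two portions), 1,4-benzoquinone (20 mol %), toluene (0.005 M), 80 °C, argon sparge
Reagents that add atoms: none
Why: The ruthenium benzylidene first exchanges with the unhindered O-vinyl group to give a tethered alkoxymethylidene, which adds across the 1,1-disubstituted alkene in a [2+2] step; cycloreversion of the ruthenacyclobutane forms C4=C5 and a ruthenium methylidene that carries the chain and releases ethylene. The closest known reaction type is ring-closing olefin metathesis of alkyl vinyl ethers to five- and six-membered cyclic enol ethers with ruthenium N-heterocyclic-carbene or molybdenum imido alkylidenes. Ring A closes as a five-membered 2,3-dihydrofuran by joining the two alkene carbons that hang from the neighbouring atoms O1 and C3, so only three atoms (O1, C2, C3) span the reacting termini and closure is entropically favoured. No stereocentre is formed; C2 and C3 are carried unchanged from the aldol. The step needs cyclisation to outrun intermolecular cross-metathesis and migration of the 1,1-disubstituted double bond: high dilution, ethylene removal, the short tether and 1,4-benzoquinone as a trap for ruthenium hydrides should secure this.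

Step 22
Reactants: 38 the 2,3-dihydrofuran of step 21
Product: 39 (2R,3S,4S)-2-[4-methoxy-3-(triisopropylsilyloxy)phenyl]-4-(DBF*-methyl)-3-[(triisopropylsilyloxy)methyl]tetrahydrofuran
Conditions: H2 (1 atm), 5% Pd/C, Et3N (1 vol %), EtOAc, rt
Reagents that add atoms: none
Why: Heterogeneous syn-hydrogenation: H2 should add to the C4=C5 enol ether from the face opposite the adjacent C3 CH2OSi group (pushed pseudo-axial by allylic strain against the C4 arylmethyl group), setting C4 (S, 3,4-cis); with no benzyl ethers to remove, an amine-moderated catalyst can be used that spares the benzylic C2–O1 and C2'–O1' bonds.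

Step 23
Reactants: 39 the tetrasilylated tetrahydrofuran of step 22
Product: 40 CNP0242386.1, 5-[(2R,3S,4S)-4-{[(2S,3R)-2-(4-hydroxy-3-methoxyphenyl)-3-(hydroxymethyl)-4-methoxy-2,3-dihydro-1-benzofuran-6-yl]methyl}-3-(hydroxymethyl)oxolan-2-yl]-2-methoxyphenol
Conditions: Bu4NF, AcOH, THF, 0 °C → rt
Reagents that add atoms: none
Why: Fluoride cleaves all four Si–O bonds (global desilylation); the acetic acid buffer keeps the phenols protonated so that the 2-(4-hydroxyaryl)dihydrobenzofuran cannot open through a quinone methide.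

**Compound list**

1 | 3-hydroxy-5-methoxybenzaldehyde | COc1cc(O)cc(C=O)c1 | starting material
2 | 3-(1,3-dioxolan-2-yl)-5-methoxyphenol | COc1cc(O)cc(c1)C1OCCO1 | intermediate
3 | 2-[3-methoxy-5-(methoxymethoxy)phenyl]-1,3-dioxolane | COCOc1cc(OC)cc(c1)C1OCCO1 | intermediate
4 | ethylene oxide | C1CO1 | starting material
5 | [4-(1,3-dioxolan-2-yl)-2-methoxy-6-(methoxymethoxy)phenyl]lithium | [Li]c1c(OC)cc(cc1OCOC)C1OCCO1 | intermediate (not isolated)
6 | 2-[4-(1,3-dioxolan-2-yl)-2-methoxy-6-(methoxymethoxy)phenyl]ethanol | OCCc1c(OC)cc(cc1OCOC)C1OCCO1 | intermediate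
7 | [4-(1,3-dioxolan-2-yl)-2-methoxy-6-(methoxymethoxy)phenyl]acetic acid | OC(=O)Cc1c(OC)cc(cc1OCOC)C1OCCO1 | intermediate
8 | (S)-4-benzyl-2-oxazolidinone | O=C1N[C@@H](Cc2ccccc2)CO1 | starting material
9 | mixed pivalic anhydride of 7 | CC(C)(C)C(=O)OC(=O)Cc1c(OC)cc(cc1OCOC)C1OCCO1 | intermediate (not isolated)
10 | (S)-4-benzyl-3-{[4-(1,3-dioxolan-2-yl)-2-methoxy-6-(methoxymethoxy)phenyl]acetyl}oxazolidin-2-one | O=C(Cc1c(OC)cc(cc1OCOC)C1OCCO1)N1[C@@H](Cc2ccccc2)COC1=O | intermediate
11 | vanillin | COc1cc(C=O)ccc1O | starting material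
12 | 3-methoxy-4-(triisopropylsilyloxy)benzaldehyde | COc1cc(C=O)ccc1O[Si](C(C)C)(C(C)C)C(C)C | intermediate
13 | Z dibutylboron enolate of 10 | CCCCB(CCCC)O\C(N1[C@@H](Cc2ccccc2)COC1=O)=C/c1c(OC)cc(cc1OCOC)C1OCCO1 | intermediate (not isolated)
14 | O-dibutylboryl aldolate of 15 | COc1cc(ccc1O[Si](C(C)C)(C(C)C)C(C)C)[C@@H](OB(CCCC)CCCC)[C@@H](C(=O)N1[C@@H](Cc2ccccc2)COC1=O)c1c(OC)cc(cc1OCOC)C1OCCO1 | intermediate (not isolated)
15 | (S)-4-benzyl-3-{(2S,3S)-2-[4-(1,3-dioxolan-2-yl)-2-methoxy-6-(methoxymethoxy)phenyl]-3-hydroxy-3-[3-methoxy-4-(triisopropylsilyloxy)phenyl]propanoyl}oxazolidin-2-one | COc1cc(ccc1O[Si](C(C)C)(C(C)C)C(C)C)[C@@H](O)[C@@H](C(=O)N1[C@@H](Cc2ccccc2)COC1=O)c1c(OC)cc(cc1OCOC)C1OCCO1 | intermediate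
16 | (1S,2R)-2-[4-(1,3-dioxolan-2-yl)-2-methoxy-6-(methoxymethoxy)phenyl]-1-[3-methoxy-4-(triisopropylsilyloxy)phenyl]propane-1,3-diol | COc1cc(ccc1O[Si](C(C)C)(C(C)C)C(C)C)[C@@H](O)[C@@H](CO)c1c(OC)cc(cc1OCOC)C1OCCO1 | intermediate
17 | (2S,3R)-3-(hydroxymethyl)-4-methoxy-2-[3-methoxy-4-(triisopropylsilyloxy)phenyl]-2,3-dihydro-1-benzofuran-6-carbaldehyde | O=Cc1cc(OC)c2c(c1)O[C@H](c1ccc(O[Si](C(C)C)(C(C)C)C(C)C)c(OC)c1)[C@H]2CO | intermediate
18 | (2S,3R)-3-[(tert-butyldimethylsilyloxy)methyl]-4-methoxy-2-[3-methoxy-4-(triisopropylsilyloxy)phenyl]-2,3-dihydro-1-benzofuran-6-carbaldehyde | O=Cc1cc(OC)c2c(c1)O[C@H](c1ccc(O[Si](C(C)C)(C(C)C)C(C)C)c(OC)c1)[C@H]2CO[Si](C)(C)C(C)(C)C | intermediate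
19 | DBF*-methanol | OCc1cc(OC)c2c(c1)O[C@H](c1ccc(O[Si](C(C)C)(C(C)C)C(C)C)c(OC)c1)[C@H]2CO[Si](C)(C)C(C)(C)C | intermediate
20 | DBF*-methyl chloride | ClCc1cc(OC)c2c(c1)O[C@H](c1ccc(O[Si](C(C)C)(C(C)C)C(C)C)c(OC)c1)[C@H]2CO[Si](C)(C)C(C)(C)C | intermediate
21 | 3-bromo-3-buten-1-ol | OCCC(Br)=C | starting material
22 | 3-bromobut-3-enoic acid | OC(=O)CC(Br)=C | intermediate
23 | (R)-4-benzyl-2-oxazolidinone | O=C1N[C@H](Cc2ccccc2)CO1 | starting material
24 | 3-bromobut-3-enoyl chloride | ClC(=O)CC(Br)=C | intermediate (not isolated)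
25 | N-lithio-(R)-4-benzyl-2-oxazolidinone | [Li]N1[C@H](Cc2ccccc2)COC1=O | intermediate (not isolated)
26 | (R)-4-benzyl-3-(3-bromobut-3-enoyl)oxazolidin-2-one | C=C(Br)CC(=O)N1[C@H](Cc2ccccc2)COC1=O | intermediate
27 | DBF*-methylzinc chloride | Cl[Zn]Cc1cc(OC)c2c(c1)O[C@H](c1ccc(O[Si](C(C)C)(C(C)C)C(C)C)c(OC)c1)[C@H]2CO[Si](C)(C)C(C)(C)C | intermediate (not isolated)
28 | (R)-4-benzyl-3-[3-(DBF*-methyl)but-3-enoyl]oxazolidin-2-one | C=C(Cc1cc(OC)c2c(c1)O[C@H](c1ccc(O[Si](C(C)C)(C(C)C)C(C)C)c(OC)c1)[C@H]2CO[Si](C)(C)C(C)(C)C)CC(=O)N1[C@H](Cc2ccccc2)COC1=O | intermediate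
29 | isovanillin | COc1ccc(C=O)cc1O | starting material
30 | 4-methoxy-3-(triisopropylsilyloxy)benzaldehyde | COc1ccc(C=O)cc1O[Si](C(C)C)(C(C)C)C(C)C | intermediate
31 | Z dibutylboron dienolate of 28 | CCCCB(CCCC)O\C(N1[C@H](Cc2ccccc2)COC1=O)=C/C(=C)Cc1cc(OC)c2c(c1)O[C@H](c1ccc(O[Si](C(C)C)(C(C)C)C(C)C)c(OC)c1)[C@H]2CO[Si](C)(C)C(C)(C)C | intermediate (not isolated)
32 | O-dibutylboryl aldolate of 33 | COc1ccc(cc1O[Si](C(C)C)(C(C)C)C(C)C)[C@H](OB(CCCC)CCCC)[C@H](C(=O)N1[C@H](Cc2ccccc2)COC1=O)C(=C)Cc1cc(OC)c2c(c1)O[C@H](c1ccc(O[Si](C(C)C)(C(C)C)C(C)C)c(OC)c1)[C@H]2CO[Si](C)(C)C(C)(C)C | intermediate (not isolated)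
33 | (R)-4-benzyl-3-[(2R)-2-{(R)-hydroxy[4-methoxy-3-(triisopropylsilyloxy)phenyl]methyl}-3-(DBF*-methyl)but-3-enoyl]oxazolidin-2-one | COc1ccc(cc1O[Si](C(C)C)(C(C)C)C(C)C)[C@H](O)[C@H](C(=O)N1[C@H](Cc2ccccc2)COC1=O)C(=C)Cc1cc(OC)c2c(c1)O[C@H](c1ccc(O[Si](C(C)C)(C(C)C)C(C)C)c(OC)c1)[C@H]2CO[Si](C)(C)C(C)(C)C | intermediate
34 | (1R,2S)-1-[4-methoxy-3-(triisopropylsilyloxy)phenyl]-2-[3-(DBF*)prop-1-en-2-yl]propane-1,3-diol | COc1ccc(cc1O[Si](C(C)C)(C(C)C)C(C)C)[C@H](O)[C@H](CO)C(=C)Cc1cc(OC)c2c(c1)O[C@H](c1ccc(O[Si](C(C)C)(C(C)C)C(C)C)c(OC)c1)[C@H]2CO[Si](C)(C)C(C)(C)C | intermediate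
35 | (1R,2S)-1-[4-methoxy-3-(triisopropylsilyloxy)phenyl]-3-methylidene-4-(DBF*)-2-[(triisopropylsilyloxy)methyl]butan-1-ol | COc1ccc(cc1O[Si](C(C)C)(C(C)C)C(C)C)[C@H](O)[C@H](CO[Si](C(C)C)(C(C)C)C(C)C)C(=C)Cc1cc(OC)c2c(c1)O[C@H](c1ccc(O[Si](C(C)C)(C(C)C)C(C)C)c(OC)c1)[C@H]2CO[Si](C)(C)C(C)(C)C | intermediate
36 | vinyl acetate | CC(=O)OC=C | starting material
37 | vinyl ether of 35 (metathesis precursor) | COc1ccc(cc1O[Si](C(C)C)(C(C)C)C(C)C)[C@H](OC=C)[C@H](CO[Si](C(C)C)(C(C)C)C(C)C)C(=C)Cc1cc(OC)c2c(c1)O[C@H](c1ccc(O[Si](C(C)C)(C(C)C)C(C)C)c(OC)c1)[C@H]2CO[Si](C)(C)C(C)(C)C | intermediate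
38 | (2R,3S)-2-[4-methoxy-3-(triisopropylsilyloxy)phenyl]-4-(DBF*-methyl)-3-[(triisopropylsilyloxy)methyl]-2,3-dihydrofuran | COc1ccc(cc1O[Si](C(C)C)(C(C)C)C(C)C)[C@@H]1OC=C(Cc2cc(OC)c3c(c2)O[C@H](c2ccc(O[Si](C(C)C)(C(C)C)C(C)C)c(OC)c2)[C@H]3CO[Si](C)(C)C(C)(C)C)[C@H]1CO[Si](C(C)C)(C(C)C)C(C)C | intermediate
39 | (2R,3S,4S)-2-[4-methoxy-3-(triisopropylsilyloxy)phenyl]-4-(DBF*-methyl)-3-[(triisopropylsilyloxy)methyl]tetrahydrofuran | COc1ccc(cc1O[Si](C(C)C)(C(C)C)C(C)C)[C@@H]1OC[C@@H](Cc2cc(OC)c3c(c2)O[C@H](c2ccc(O[Si](C(C)C)(C(C)C)C(C)C)c(OC)c2)[C@H]3CO[Si](C)(C)C(C)(C)C)[C@H]1CO[Si](C(C)C)(C(C)C)C(C)C | intermediate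
40 | CNP0242386.1 | COc1ccc([C@@H]2OC[C@@H](Cc3cc(OC)c4c(c3)O[C@H](c3ccc(O)c(OC)c3)[C@H]4CO)[C@H]2CO)cc1O | target

**Totals**

Total steps: 23. Longest linear sequence: 19 (steps 1–5, 7–12, 15, 17–23, from compound 1).

**Three steps most likely to fail**

Step 21 (ring-closing metathesis). The catalyst may be parked as the slow alkoxymethylidene on the vinyl ether and engage the hindered 1,1-disubstituted alkene too slowly, so that catalyst decay or double-bond migration wins. Within the step, Mo(=CHCMe2Ph)(=N-2,6-i-Pr2C6H3)[OCMe(CF3)2]2 can replace the ruthenium catalyst. The fallback makes the enol ether by elimination instead of metathesis. It sets out from 35: hydroboration with 9-BBN and oxidation with NaBO3 should give the 1,4-diol F1 (both C4 epimers serve). TEMPO/PhI(OAc)2 should oxidise it through the lactol to the γ-lactone F2, and DIBAL-H at –78 °C should give the lactol F3. MsCl/Et3N should then dehydrate F3 towards C4, the only β-carbon bearing hydrogen, and the route is rejoined at 38.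

Step 22 (hydrogenation). Hydrogen may be delivered to both faces of the enol ether because the C2 aryl group on the lower face competes with the C3 substituent, or the benzylic C2–O1 bond may be hydrogenolysed. The fallback uses acyclic stereocontrol instead of ring-face control. It sets out from 35: hydroboration with 9-BBN should attack anti to the C2 branch on the conformer whose C3–H eclipses the alkene, and NaBO3 oxidation should then give the (4S)-1,4-diol F4. Selective sulfonylation of the primary hydroxyl (TsCl, Et3N, DMAP cat.) should give the primary tosylate F5. NaH in THF should close ring A by Williamson etherification with retention at C2, and the route is rejoined at 39.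

Step 20 (O-vinylation). Vinyl transfer to the hindered benzylic alcohol may be slow, iridium hydrides may move the 1,1-disubstituted double bond, or the ionisable benzylic C–O bond may suffer at 100 °C. The fallback uses carbonyl methylenation instead of transvinylation. It sets out from 35: formylation with acetic formic anhydride and pyridine should give the formate ester F6. Tebbe methylenation with Cp2Ti(μ-Cl)(μ-CH2)AlMe2 (pyridine, THF, –40 °C → rt) should convert the formyl C=O into the vinyl ether, and the route is rejoined at 37.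

**Further compounds**

F1 | step 21 | 1,4-diol from hydroboration of 35 (C4 epimers) | COc1ccc(cc1O[Si](C(C)C)(C(C)C)C(C)C)[C@H](O)[C@H](CO[Si](C(C)C)(C(C)C)C(C)C)C(CO)Cc1cc(OC)c2c(c1)O[C@H](c1ccc(O[Si](C(C)C)(C(C)C)C(C)C)c(OC)c1)[C@H]2CO[Si](C)(C)C(C)(C)C
F2 | step 21 | γ-lactone (ring A with C5=O, C4 epimers) | COc1ccc(cc1O[Si](C(C)C)(C(C)C)C(C)C)[C@@H]1OC(=O)C(Cc2cc(OC)c3c(c2)O[C@H](c2ccc(O[Si](C(C)C)(C(C)C)C(C)C)c(OC)c2)[C@H]3CO[Si](C)(C)C(C)(C)C)[C@H]1CO[Si](C(C)C)(C(C)C)C(C)C
F3 | step 21 | lactol (ring A with C5–OH, C4 and C5 epimers) | COc1ccc(cc1O[Si](C(C)C)(C(C)C)C(C)C)[C@@H]1OC(O)C(Cc2cc(OC)c3c(c2)O[C@H](c2ccc(O[Si](C(C)C)(C(C)C)C(C)C)c(OC)c2)[C@H]3CO[Si](C)(C)C(C)(C)C)[C@H]1CO[Si](C(C)C)(C(C)C)C(C)C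
F4 | step 22 | (4S)-1,4-diol from stereoselective hydroboration of 35 | COc1ccc(cc1O[Si](C(C)C)(C(C)C)C(C)C)[C@H](O)[C@H](CO[Si](C(C)C)(C(C)C)C(C)C)[C@@H](CO)Cc1cc(OC)c2c(c1)O[C@H](c1ccc(O[Si](C(C)C)(C(C)C)C(C)C)c(OC)c1)[C@H]2CO[Si](C)(C)C(C)(C)C
F5 | step 22 | primary tosylate of F4 | COc1ccc(cc1O[Si](C(C)C)(C(C)C)C(C)C)[C@H](O)[C@H](CO[Si](C(C)C)(C(C)C)C(C)C)[C@@H](COS(=O)(=O)c1ccc(C)cc1)Cc1cc(OC)c2c(c1)O[C@H](c1ccc(O[Si](C(C)C)(C(C)C)C(C)C)c(OC)c1)[C@H]2CO[Si](C)(C)C(C)(C)C
F6 | step 20 | formate ester of 35 | COc1ccc(cc1O[Si](C(C)C)(C(C)C)C(C)C)[C@H](OC=O)[C@H](CO[Si](C(C)C)(C(C)C)C(C)C)C(=C)Cc1cc(OC)c2c(c1)O[C@H](c1ccc(O[Si](C(C)C)(C(C)C)C(C)C)c(OC)c1)[C@H]2CO[Si](C)(C)C(C)(C)C
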